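**Plan**

- Retrosynthetic cuts, in order: the C6–allyl bond (decarboxylative allylic alkylation of an allyl enol carbonate); the ketal C4–OAr bond, with a temporary C4–C6 bond put in its place (ring opening of a donor–acceptor cyclopropane by phenol 14); the C5–C6 bond (intramolecular cyclopropanation of an acyclic diazoketone built from 2,3-dimethoxybutadiene, a trichloroacetyl carbon and a diazomethane carbon).
- Enabling feature: in the cyclohexenone ring the ketal carbon C4 and the ketone carbon C1 are 1,4-related through C5–C6. This γ-keto ketal is the retron of a 2-alkoxycyclopropyl ketone opened by an O–H nucleophile, here 4,5-dimethoxybicyclo[3.1.0]hex-3-en-2-one, a strained valence isomer of 3,4-dimethoxyphenol.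
- Forward order: acyclic chain; then cyclopentenone and cyclopropane in one step (C5–C6 formed); then the six-membered ring by fragmentation of the extra C4–C6 bond with the phenol; then the allyl group.
- Stereochemistry: the cyclopropane stereocentres are racemic and are erased. C4 (R) is set by a chiral phosphoric acid in the enantioconvergent ring opening. C6 (S) is set in the allylation by the chiral diphosphine complex of zerovalent palladium generated from Pd2(dba)3, which also turns residual (4S) material into the separable trans diastereomer.

Key step: step 4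

Remark: ring atoms are numbered as in the name of the target (C1 C=O, C2 =CH, C3 C–OMe, C4 ketal, C5 CH2, C6 CH–allyl). Compound 10 is racemic by design and one enantiomer is drawn; both give the same cation in step 7.

**Route**

Step 1
Reactants: 1 2,3-dimethoxybuta-1,3-diene; 2 trichloroacetyl chloride
Product: 3 (E)-1,1,1-trichloro-4,5-dimethoxyhexa-3,5-dien-2-one
Conditions: pyridine, CH2Cl2, −10 °C to rt
Reagents that add atoms: trichloroacetyl chloride (2), O=C(Cl)C(Cl)(Cl)Cl
Why: Friedel–Crafts-type C-acylation of an enol ether at its CH2 terminus with loss of HCl to pyridine; it should stop after one acylation because the second enol ether becomes conjugated to the new acceptor, and the stable E enone places the acyl group cis to the methoxyvinyl group.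

Step 2
Reactants: 3 (E)-1,1,1-trichloro-4,5-dimethoxyhexa-3,5-dien-2-one; 4 lithium hydroxide
Product: 5 lithium (E)-3,4-dimethoxypenta-2,4-dienoate
Conditions: LiOH·H2O (1.05 equiv), THF/H2O, 0 °C; freeze-dry
Reagents that add atoms: lithium hydroxide (4), [Li+].[OH-]
Why: haloform-type cleavage, in which hydroxide adds to the activated carbonyl and the trichloromethyl group leaves as chloroform; isolating the lithium salt keeps the enol ethers away from acid.

Step 3
Reactants: 5 lithium (E)-3,4-dimethoxypenta-2,4-dienoate; 6 (trimethylsilyl)diazomethane
Product: 9 (E)-1-diazo-4,5-dimethoxyhexa-3,5-dien-2-one, via mixed carbonic anhydride 7 (not isolated), via C-silyl diazoketone 8 (not isolated)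
Conditions: i-BuOCOCl, THF, −15 °C; then Me3SiCHN2, MeCN, 0 °C to rt; aq NaHCO3
Reagents that add atoms: (trimethylsilyl)diazomethane (6), C[Si](C)(C)C=[N+]=[N-]
Why: Arndt–Eistert-type C-acylation of a diazoalkane by a mixed anhydride, followed by protodesilylation on aqueous work-up; the conditions are neutral to basic throughout, so the enol ethers should survive.

Step 4
Reactants: 9 (E)-1-diazo-4,5-dimethoxyhexa-3,5-dien-2-one
Product: 10 (1RS,5RS)-4,5-dimethoxybicyclo[3.1.0]hex-3-en-2-one (racemic, cis-fused)
Conditions: Rh2(OAc)4 (1 mol %), CH2Cl2, rt, slow addition of 9; filtration through basic Al2O3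
Reagents that add atoms: none
Why: Rh2(OAc)4 turns the diazoketone into an electrophilic rhodium carbenoid at C1 of 9, which is attacked by the CH2 terminus of the 2-methoxyvinyl group (this is the C5–C6 bond of 18) and then closes onto the methoxy-bearing carbon, so the cyclopropane holds one bond that is kept and one sacrificial bond (C4–C6 in target numbering). The closest known reaction type is the intramolecular cyclopropanation of unsaturated α-diazoketones to bicyclo[3.1.0]hexan-2-ones, together with the Rh2(OAc)4-catalysed cyclopropanation of enol ethers. The cyclopentenone closes in the 5-exo sense onto the internal carbon of the 1,1-disubstituted alkene and the three-membered ring by [2+1] addition across that alkene, the E enone holding carbenoid and alkene cis. The two bridgehead stereocentres can only be cis-fused and arise as a racemate, which is accepted because both are destroyed in step 7. The step needs chemoselectivity for the terminal enol ether over the vinylogous-ester C=C, over the methoxy oxygens (oxonium ylides) and over carbene dimerisation; the higher nucleophilicity of the unconjugated CH2 terminus, the trans placement of the C4 methoxy group of 9 away from the carbenoid and the slow addition should secure it.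

Step 5
Reactants: 11 3,4-dimethoxyphenol; 12 allyl bromide
Product: 13 4-(allyloxy)-1,2-dimethoxybenzene
Conditions: K2CO3, acetone, reflux
Reagents that add atoms: allyl bromide (12), C=CCBr
Why: Williamson ether synthesis of a phenoxide with a primary allylic bromide.

Step 6
Reactants: 13 4-(allyloxy)-1,2-dimethoxybenzene
Product: 14 2-allyl-4,5-dimethoxyphenol
Conditions: N,N-diethylaniline, 190 °C
Reagents that add atoms: none
Why: aromatic Claisen rearrangement ([3,3] shift, then tautomerisation), which should go mainly to the ortho position that is not flanked by a methoxy group.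

Step 7
Reactants: 10 (1RS,5RS)-4,5-dimethoxybicyclo[3.1.0]hex-3-en-2-one; 14 2-allyl-4,5-dimethoxyphenol
Product: 15 (R)-4-(2-allyl-4,5-dimethoxyphenoxy)-3,4-dimethoxycyclohex-2-en-1-one
Conditions: 14 (2 equiv), 3,3′-bis(2,4,6-triisopropylphenyl)-1,1′-binaphthyl-2,2′-diyl hydrogen phosphate (5 mol %; the enantiomer that delivers (R)-15), 4 Å MS, toluene, −40 °C; then Et3N
Reagents that add atoms: none
Why: Proposed new method: the phosphoric acid protonates the ketone oxygen of the donor–acceptor cyclopropane, the internal C1–C5 bond of the bicycle (acceptor carbon to methoxy donor carbon) heterolyses to a hydroxy-substituted methoxycarbenium ion paired with the chiral phosphate, and the phosphate-bound phenol adds through oxygen to one enantiotopic face of the carbenium carbon before the dienol tautomerises to the enone; both enantiomers of 10 give the same planar cation, so the opening is enantioconvergent and the catalyst alone should set C4 (R) (the sense of induction is to be established on the first run); because this cation is the C-protonated form of 3,4-dimethoxyphenol, the step must favour O-capture over loss of a proton from the ring CH2 (C5 of the target) and over C-alkylation of the phenol, which low temperature, excess phenol, ion-pair collapse and a basic quench are meant to secure; the closest known reaction types are the acid-catalysed alcoholysis of 2-alkoxycyclopropyl ketones to γ-keto ketals and chiral-phosphoric-acid-catalysed asymmetric acetalisations of oxocarbenium ion pairs.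

Step 8
Reactants: 15 (R)-4-(2-allyl-4,5-dimethoxyphenoxy)-3,4-dimethoxycyclohex-2-en-1-one; 16 allyl chloroformate
Product: 17 allyl [(4R)-4-(2-allyl-4,5-dimethoxyphenoxy)-4,5-dimethoxycyclohexa-1,5-dien-1-yl] carbonate
Conditions: NaN(SiMe3)2, TMEDA, THF, −78 °C; then allyl chloroformate
Reagents that add atoms: allyl chloroformate (16), C=CCOC(Cl)=O
Why: kinetic deprotonation of the vinylogous ester at C6 (α′) and O-acylation of the sodium enolate by the hard chloroformate should give the enol carbonate without touching the ketal centre.

Step 9
Reactants: 17 allyl [(4R)-4-(2-allyl-4,5-dimethoxyphenoxy)-4,5-dimethoxycyclohexa-1,5-dien-1-yl] carbonate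
Product: 18 (4R,6S)-6-allyl-4-(2-allyl-4,5-dimethoxyphenoxy)-3,4-dimethoxycyclohex-2-en-1-one
Conditions: Pd2(dba)3·CHCl3 (2.5 mol %), trans-N,N′-bis[2-(diphenylphosphino)benzoyl]cyclohexane-1,2-diamine (6 mol %; ligand enantiomer chosen for the 6S product), toluene, rt
Reagents that add atoms: none
Why: Tsuji–Trost-type decarboxylative asymmetric allylic alkylation, in which zerovalent palladium ionises the allyl carbonate, CO2 is lost and the π-allyl/enolate ion pair recombines at C6; the chiral diphosphine should control the enolate face and set C6 (S), cis to the aryloxy group (one calibration run settles the choice of ligand enantiomer), the base-free conditions avoid epimerisation and double allylation, and any (4S) material from step 7 ends as the separable trans diastereomer.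

**Compound list**

1 | 2,3-dimethoxybuta-1,3-diene | C=C(OC)C(OC)=C | starting material
2 | trichloroacetyl chloride | O=C(Cl)C(Cl)(Cl)Cl | starting material
3 | (E)-1,1,1-trichloro-4,5-dimethoxyhexa-3,5-dien-2-one | O=C(/C=C(/OC)C(OC)=C)C(Cl)(Cl)Cl | intermediate
4 | lithium hydroxide | [Li+].[OH-] | starting material
5 | lithium (E)-3,4-dimethoxypenta-2,4-dienoate | [Li+].[O-]C(=O)/C=C(/OC)C(OC)=C | intermediate
6 | (trimethylsilyl)diazomethane | C[Si](C)(C)C=[N+]=[N-] | starting material
7 | isobutyl carbonic (E)-3,4-dimethoxypenta-2,4-dienoic anhydride (not isolated) | CC(C)COC(=O)OC(=O)/C=C(/OC)C(OC)=C | intermediate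
8 | (E)-1-diazo-4,5-dimethoxy-1-(trimethylsilyl)hexa-3,5-dien-2-one (not isolated) | C[Si](C)(C)C(=[N+]=[N-])C(=O)/C=C(/OC)C(OC)=C | intermediate
9 | (E)-1-diazo-4,5-dimethoxyhexa-3,5-dien-2-one | [N-]=[N+]=CC(=O)/C=C(/OC)C(OC)=C | intermediate
10 | (1RS,5RS)-4,5-dimethoxybicyclo[3.1.0]hex-3-en-2-one (racemic; (1S,5S) enantiomer drawn) | O=C1C=C(OC)[C@]2(OC)C[C@H]12 | intermediate
11 | 3,4-dimethoxyphenol | COc1ccc(O)cc1OC | starting material
12 | allyl bromide | C=CCBr | starting material
13 | 4-(allyloxy)-1,2-dimethoxybenzene | C=CCOc1ccc(OC)c(OC)c1 | intermediate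
14 | 2-allyl-4,5-dimethoxyphenol | C=CCc1cc(OC)c(OC)cc1O | intermediate
15 | (R)-4-(2-allyl-4,5-dimethoxyphenoxy)-3,4-dimethoxycyclohex-2-en-1-one | C=CCc1cc(OC)c(OC)cc1O[C@]1(OC)CCC(=O)C=C1OC | intermediate
16 | allyl chloroformate | C=CCOC(Cl)=O | starting material
17 | allyl [(4R)-4-(2-allyl-4,5-dimethoxyphenoxy)-4,5-dimethoxycyclohexa-1,5-dien-1-yl] carbonate | C=CCc1cc(OC)c(OC)cc1O[C@]1(OC)CC=C(OC(=O)OCC=C)C=C1OC | intermediate
18 | (4R,6S)-6-allyl-4-(2-allyl-4,5-dimethoxyphenoxy)-3,4-dimethoxycyclohex-2-en-1-one | C=CCc1cc(OC)c(OC)cc1O[C@]1(OC)C[C@H](CC=C)C(=O)C=C1OC | target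

**Count**

Total steps: 9. Longest linear sequence: 7 (steps 1, 2, 3, 4, 7, 8, 9).

**Steps most likely to fail**

Step 7 (Proposed new method). The cation formed on ring opening may lose a proton from the ring CH2 group at C5 and aromatise to 3,4-dimethoxyphenol before it is captured, the phenol may react at carbon, or the chiral phosphate may discriminate the two faces poorly. The fallback uses known chemistry, sets out from 10 and 14 and comes back at 18. It answers the loss of stereocontrol, not the aromatisation. The cyclopropane is opened without asymmetric induction by pyridinium p-toluenesulfonate and an excess of 14 in toluene, the ordinary acid-catalysed alcoholysis of a 2-alkoxycyclopropyl ketone. This should give racemic 4-(2-allyl-4,5-dimethoxyphenoxy)-3,4-dimethoxycyclohex-2-en-1-one F1 as the ketal. NaN(SiMe3)2 and allyl chloroformate 16, used as in step 8, then convert it into racemic allyl [4-(2-allyl-4,5-dimethoxyphenoxy)-4,5-dimethoxycyclohexa-1,5-dien-1-yl] carbonate F2 for the allylation. This carbonate is submitted to the conditions of step 9, where the catalyst made from Pd2(dba)3 and the chiral diphosphine acts divergently on the racemate. The 4R half should give 18 and the 4S half the trans diastereomer (4S,6S)-6-allyl-4-(2-allyl-4,5-dimethoxyphenoxy)-3,4-dimethoxycyclohex-2-en-1-one F3 which is removed by chromatography, at the cost of half the material.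

Step 4. The carbenoid may be diverted to an oxonium ylide at a methoxy oxygen or to carbene dimers, or the strained push–pull cyclopropane may open on isolation and aromatise. The fallback forms the same C5–C6 bond by enolate alkylation on a ketal made in the open chain, where no aromatisation is possible, so it also avoids the cation of step 7. It sets out from 5 and 14 and comes back at 18.
- Salt 5 is activated as in step 3 through the mixed anhydride 7 and treated with N,O-dimethylhydroxylamine hydrochloride and Et3N to give the amide (E)-N,3,4-trimethoxy-N-methylpenta-2,4-dienamide F4 in the first operation.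
- MeMgBr then gives the methyl ketone (E)-4,5-dimethoxyhexa-3,5-dien-2-one F5 after aqueous work-up.
- Dimethyldioxirane in acetone at −78 °C should epoxidise only the terminal enol ether to racemic (E)-4-methoxy-4-(2-methoxyoxiran-2-yl)but-3-en-2-one F6 which is not isolated.
- Phenol 14 opens this epoxy ether at the ketal carbon to give racemic (E)-5-(2-allyl-4,5-dimethoxyphenoxy)-6-hydroxy-4,5-dimethoxyhex-3-en-2-one F7 as a primary alcohol.
- Tf2O and 2,6-di-tert-butylpyridine convert the alcohol into racemic (E)-2-(2-allyl-4,5-dimethoxyphenoxy)-2,3-dimethoxy-5-oxohex-3-en-1-yl trifluoromethanesulfonate F8 at low temperature.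
- LiN(SiMe3)2 in THF then forms the methyl ketone enolate, which should close the six-membered ring by 6-(enolendo)-exo-tet displacement to the racemic ketal F1 described above.
- F1 is carried through F2 to 18 as in the fallback for step 7, the 4S half again ending as F3 and being removed.

Step 9. Zerovalent palladium may also ionise the tertiary allylic aryl ether at C4, the electron-rich dienyl carbonate may lose 14 and aromatise, or ligand control may be mismatched with the ketal centre. The fallback sets out from 15 and comes back at 18. The lithium enolate of 15 is made with LiN(SiMe3)2 in THF at −78 °C and alkylated at the α′ position with allyl bromide 12 under substrate control. This should give 18 together with its C6 epimer (4R,6R)-6-allyl-4-(2-allyl-4,5-dimethoxyphenoxy)-3,4-dimethoxycyclohex-2-en-1-one F9 which is separated, equilibrated at C6 with catalytic DBU and recycled.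

**Further compounds**

F1 | step 7 | racemic 4-(2-allyl-4,5-dimethoxyphenoxy)-3,4-dimethoxycyclohex-2-en-1-one | C=CCc1cc(OC)c(OC)cc1OC1(OC)CCC(=O)C=C1OC
F2 | step 7 | racemic allyl [4-(2-allyl-4,5-dimethoxyphenoxy)-4,5-dimethoxycyclohexa-1,5-dien-1-yl] carbonate | C=CCc1cc(OC)c(OC)cc1OC1(OC)CC=C(OC(=O)OCC=C)C=C1OC
F3 | step 7 | (4S,6S)-6-allyl-4-(2-allyl-4,5-dimethoxyphenoxy)-3,4-dimethoxycyclohex-2-en-1-one | C=CCc1cc(OC)c(OC)cc1O[C@@]1(OC)C[C@H](CC=C)C(=O)C=C1OC
F4 | step 4 | (E)-N,3,4-trimethoxy-N-methylpenta-2,4-dienamide | CON(C)C(=O)/C=C(/OC)C(OC)=C
F5 | step 4 | (E)-4,5-dimethoxyhexa-3,5-dien-2-one | CC(=O)/C=C(/OC)C(OC)=C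
F6 | step 4 | racemic (E)-4-methoxy-4-(2-methoxyoxiran-2-yl)but-3-en-2-one | CC(=O)/C=C(/OC)C1(OC)CO1
F7 | step 4 | racemic (E)-5-(2-allyl-4,5-dimethoxyphenoxy)-6-hydroxy-4,5-dimethoxyhex-3-en-2-one | CC(=O)/C=C(/OC)C(OC)(CO)Oc1cc(OC)c(OC)cc1CC=C
F8 | step 4 | racemic (E)-2-(2-allyl-4,5-dimethoxyphenoxy)-2,3-dimethoxy-5-oxohex-3-en-1-yl trifluoromethanesulfonate | CC(=O)/C=C(/OC)C(OC)(COS(=O)(=O)C(F)(F)F)Oc1cc(OC)c(OC)cc1CC=C
F9 | step 9 | (4R,6R)-6-allyl-4-(2-allyl-4,5-dimethoxyphenoxy)-3,4-dimethoxycyclohex-2-en-1-one | C=CCc1cc(OC)c(OC)cc1O[C@]1(OC)C[C@@H](CC=C)C(=O)C=C1OC
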